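In a one-step world with a first-order step, a rate fades along one exponential, and the target still to come is the present rate times its time constant. These flasks are not that world, but I can use the rule piecewise.

| flask | starting material | free catalyst | time |
|---|---|---|---|
| south-west | 250 mM | 5.00 mM |  |
| south-east | 250 mM | 2.50 mM |  |
| north-east | 500 mM | 5.00 mM |  |
| west | 250 mM | 5.00 mM | 250 h |

- south-west run (time / h: [target] / mM): 10: 48.4; 21: 92.4; 31: 121.9; 41: 146.3; 52: 163.5; 62: 173.9
- south-east run (time / h: [target] / mM): 10: 12.4; 21: 23.1; 31: 33.4; 41: 40.6; 52: 48.9; 62: 56.9
- north-east run (time / h: [target] / mM): 10: 48.3; 21: 94.3; 31: 133.6; 41: 166.4; 52: 200.0; 62: 224.1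

(standard deviation of a reading: 1 mM)

- order of the initial rate in [starting material], near the charge of the south-west run, the rate being that where two percent of its starting material are target (one fixed amount of target, the same in the runs compared)
- order of the initial rate in [free catalyst], near the charge of the south-west run, the rate being that where two percent of its starting material are target
- target in the west run at 250 h, as a share of the starting material charged

- Overall: starting material -> target, with free catalyst as catalyst.
- Constant volume, constant temperature.
- The analysis sees a species whether free or bound.
- An order is taken over about fifteen percent of the charge, up and down.

First the opening hours. At 10 h the south-west run has turned 19.4 % of its charge. The north-east run has turned 9.66 %, half that share of twice the charge, so the two make target at one rate. The south-east run, with half the free catalyst, has turned 4.96 %, a quarter of the south-west share. I read an order in catalyst of 1.96 and one close to zero in starting material.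

Then the middle. By 31 h the south-west run stands at 48.8 %, and the next 31.0 h add 20.8 %. The south-east run fades too: its second 31.0 h give 70.4 % of what its first gave, and at 62 h it stands at 22.8 % turned.

Now the end. In the south-west run the rate falls from 0.00976 h⁻¹ of the charge between 31 h and 41 h to 0.00416 h⁻¹ between 52 h and 62 h. Those windows give 24.6 h. This is the fading time, the time in which a rate falls by the factor e, an apparent first-order time constant. In the south-west run at 57.0 h the target stands near 67.5 %, and rate times fading time adds 10.2 %. The west run repeats that charge, so I commit to 77.7 % at 250 h.

The forecast gives an order of 0.06 in starting material (−0.05 to 0.25), an order of 1.9 in free catalyst (1.5 to 2.1) and 94 % for the west run (86 % to 99 %), reasoning that “either target inhibits or catalyst decays”. My figure for the west run is lower.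

The flask gives an order of 0.16 in starting material, an order of 2.0 in free catalyst and 76.7 % for the west run.

    free catalyst + starting material ⇌ catalyst-substrate complex, settled at all times (3.000 M⁻¹)
    catalyst-substrate complex + free catalyst → target + 2 free catalyst (842.4 M⁻¹ h⁻¹)
    free catalyst + starting material → spent catalyst + starting material (0.03445 M⁻¹ h⁻¹)
    starting material → decomposed substrate (0.008748 h⁻¹)

A power law fitted to the runs leaves a root mean square residual of 10 in units of the scatter and puts the west run at 100 %. In the south-east run, the windows from the start to 31 h and from 31 h to 62 h, read as one exponential, give a fading time of 88.2 h and an estimated ceiling of 45.1 %, which puts a quarter of the charge at 71.3 h; the south-east run reaches it at 73.7 h.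

(The earlier runs and the new flask stem from a simulated flask for an exercise; noise was put on by code.)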